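**Strategy.** Ring B, not the diaryl ether bond, is disconnected: its six carbons are assembled on the ring A oxygen. Ring B has a C-methyl between two oxygen-bearing carbons (depsidone ester O and phenol OH), with the lactone carboxyl next to the phenol carbon and the lactol carbon next to the aryloxy carbon. An alkenyl(alkoxycarbonyl)ketene and 1-siloxypropyne deliver exactly this pattern. Irradiating an (E)-β-aryloxy enone diazo ketoester that already carries ring A triggers Wolff shift, (2+2) addition, 4π opening and 6π closure, forming four ring B bonds and the arene in one operation. Lactonisation, lactol release and resolution as a 1-phenylethyl acetal finish the route.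

Key step: step 12

Remark on the chemistry: the lactol carbon of a 3-hydroxyphthalide can epimerise through its ring-opened formyl acid, so this centre is fixed as a separable mixed acetal and the (R)-lactol is released only in the last step under neutral aprotic conditions; the product should be kept cold and free of acid and base.

Notation: Ar = 2-(allyloxycarbonyl)-6-[(tert-butyldiphenylsilyloxy)methyl]-5-methoxy-3-methylphenyl (ring A, bound through its phenol oxygen). Ring B is numbered C1 (aryloxy carbon), C2 (carbon bearing the depsidone ester oxygen), C3 (methyl), C4 (phenol), C5 (lactone carboxyl), C6 (lactol carbon).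

Step 1
Reactants: 1 orsellinic acid (2,4-dihydroxy-6-methylbenzoic acid)
Product: 2 allyl 2,4-dihydroxy-6-methylbenzoate
Conditions: allyl bromide, KHCO3, DMF, rt
Reagents that add atoms: allyl bromide, C=CCBr
Why: Carboxylate O-alkylation (SN2); hydrogencarbonate deprotonates only the carboxylic acid, so both phenols stay free.

Step 2
Reactants: 2 allyl 2,4-dihydroxy-6-methylbenzoate
Product: 3 allyl 2-hydroxy-4-methoxy-6-methylbenzoate
Conditions: MeI (1.05 equiv), K2CO3, acetone, 40 °C
Reagents that add atoms: iodomethane, CI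
Why: Williamson etherification; the 2-OH is hydrogen-bonded to the ester carbonyl, so the 4-OH should be methylated selectively.

Step 3
Reactants: 3 allyl 2-hydroxy-4-methoxy-6-methylbenzoate
Product: 4 allyl 3-formyl-2-hydroxy-4-methoxy-6-methylbenzoate
Conditions: MgCl2, Et3N, (CH2O)n, MeCN, reflux
Reagents that add atoms: paraformaldehyde (formaldehyde), C=O
Why: Magnesium-mediated ortho-formylation of a phenol (Casnati–Skattebøl); the magnesium phenoxide delivers formaldehyde to the only free ortho position, and a second formaldehyde oxidises the benzylic alkoxide by hydride transfer.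

Step 4
Reactants: 4 allyl 3-formyl-2-hydroxy-4-methoxy-6-methylbenzoate
Product: 5 allyl 2-hydroxy-3-(hydroxymethyl)-4-methoxy-6-methylbenzoate
Conditions: NaBH4, THF/MeOH, 0 °C
Reagents that add atoms: none
Why: Borohydride reduction of the aldehyde; the hindered benzoate ester is not reduced at this temperature.

Step 5
Reactants: 5 allyl 2-hydroxy-3-(hydroxymethyl)-4-methoxy-6-methylbenzoate
Product: 6 allyl 3-[(tert-butyldiphenylsilyloxy)methyl]-2-hydroxy-4-methoxy-6-methylbenzoate (ring A phenol, ArOH)
Conditions: TBDPSCl, imidazole, CH2Cl2, 0 °C → rt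
Reagents that add atoms: tert-butyl(chloro)diphenylsilane, CC(C)(C)[Si](Cl)(c1ccccc1)c1ccccc1
Why: Silylation of the primary alcohol; the phenol is hindered and hydrogen-bonded to the ester, so the bulky silyl chloride should select the primary hydroxyl.

Step 6
Reactants: 7 methyl 3,3-dimethoxypropanoate
Product: 9 methyl (Z)-2-(dimethoxymethyl)-3-(tosyloxy)acrylate, via sodium formyl enolate 8 (not isolated)
Conditions: HCO2Me, NaH, THF, 0 °C → rt; evaporate; TsCl, MeCN, 0 °C → rt
Reagents that add atoms: methyl formate, COC=O; p-toluenesulfonyl chloride, Cc1ccc(cc1)S(=O)(=O)Cl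
Why: Crossed Claisen formylation gives the stabilised enolate, which is O-sulfonylated to an enol tosylate; its geometry does not matter because the next step equilibrates it.

Step 7
Reactants: 6 ring A phenol ArOH; 9 methyl (Z)-2-(dimethoxymethyl)-3-(tosyloxy)acrylate
Product: 10 methyl (E)-3-(aryloxy)-2-(dimethoxymethyl)acrylate (aryl = Ar)
Conditions: Cs2CO3, MeCN, rt → 50 °C
Reagents that add atoms: none
Why: Addition–elimination (vinylic substitution) of the phenoxide at the unhindered β-carbon; reversible addition should leave the aryloxy group trans to the ester, the preferred geometry of α-substituted β-alkoxyacrylates.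

Step 8
Reactants: 10 methyl (E)-3-(aryloxy)-2-(dimethoxymethyl)acrylate
Product: 11 (E)-3-(aryloxy)-2-(dimethoxymethyl)acrylic acid
Conditions: Me3SnOH, 1,2-dichloroethane, 70 °C; cold 0.1 M HCl wash
Reagents that add atoms: trimethyltin hydroxide, C[Sn](C)(C)O
Why: Tin-hydroxide ester hydrolysis by acyl transfer without free hydroxide, which could attack the β-carbon and expel the phenoxide; the di-ortho-substituted allyl benzoate is too hindered to react.

Step 9
Reactants: 11 (E)-3-(aryloxy)-2-(dimethoxymethyl)acrylic acid; 12 mono-tert-butyl malonate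
Product: 14 tert-butyl (E)-5-(aryloxy)-4-(dimethoxymethyl)-3-oxopent-4-enoate, via acyl imidazolide 13 (not isolated)
Conditions: CDI, THF, rt; then 12, MgCl2, Et3N, THF/MeCN, rt → 40 °C; pH 5 work-up
Reagents that add atoms: none
Why: Masamune–Brooks homologation; the acyl imidazolide C-acylates the magnesium malonate and the adduct loses CO2.

Step 10
Reactants: 14 tert-butyl (E)-5-(aryloxy)-4-(dimethoxymethyl)-3-oxopent-4-enoate
Product: 15 tert-butyl (E)-5-(aryloxy)-2-diazo-4-(dimethoxymethyl)-3-oxopent-4-enoate (diazo ketoester carrying ring A)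
Conditions: 4-acetamidobenzenesulfonyl azide, Et3N, MeCN, 0 °C → rt
Reagents that add atoms: 4-acetamidobenzenesulfonyl azide, CC(=O)Nc1ccc(cc1)S(=O)(=O)N=[N+]=[N-]
Why: Regitz diazo transfer to the active methylene of a β-keto ester.

Step 11
Reactants: 16 ethyl acetate
Product: 19 1-(triisopropylsilyloxy)prop-1-yne, via lithium dibromoenolate 17 (not isolated), via lithium propynolate 18 (not isolated)
Conditions: CH2Br2, lithium 2,2,6,6-tetramethylpiperidide, THF, −78 °C; nBuLi, −78 °C → rt; TIPSCl, −78 °C → rt
Reagents that add atoms: dibromomethane, BrCBr; chlorotriisopropylsilane, CC(C)[Si](Cl)(C(C)C)C(C)C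
Why: Kowalski ester homologation stopped at the ynolate; bromine–lithium exchange on the dibromoenolate triggers a 1,2-shift to the ynolate, which the bulky silyl chloride traps on oxygen.

Step 12
Reactants: 15 diazo ketoester carrying ring A; 19 1-(triisopropylsilyloxy)prop-1-yne
Product: 24 allyl 2-[3-(tert-butoxycarbonyl)-2-(dimethoxymethyl)-6-hydroxy-5-methyl-4-(triisopropylsilyloxy)phenoxy]-3-[(tert-butyldiphenylsilyloxy)methyl]-4-methoxy-6-methylbenzoate, via vinylketene 20 (not isolated), via siloxycyclobutenone 21 (not isolated), via dienylketene 22 (not isolated), via cyclohexadienone 23 (not isolated)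
Conditions: 19 (3 equiv), hν (300 nm), degassed 1,2-dichloroethane, rt; then 80 °C
Reagents that add atoms: none
Why: Proposed new method: light expels N2 from 15 and the alkenyl group shifts to the carbene carbon (Wolff rearrangement, C5–C6 bond) to give alkenyl(tert-butoxycarbonyl)ketene 20; the nucleophilic methyl-bearing carbon of 19 adds to the ketene carbonyl carbon and closure gives the (2+2) adduct 21 (C2–C3 and C4–C5 bonds), which opens in a thermal 4π step to dienylketene 22 and closes in a 6π step onto the aryloxy-bearing carbon (C1–C2 bond) to dienone 23, whose enolisation gives 24. The closest known reaction type is the photochemical Wolff-based vinylketene benzannulation of α-diazo enones with siloxyalkynes to resorcinol monosilyl ethers; the ester on the diazo carbon and the β-aryloxy group are the untested features. Ring B is the only ring closed, by 6π electrocyclisation followed by tautomerisation to the arene, and no stereocenter is formed. The step needs one orientation in the (2+2) addition, and the siloxy group secures it by polarising the alkyne so that its methyl-bearing carbon bonds to the ketene carbon, which places the methyl between the two oxygens and the ester beside the siloxy carbon. The E enol ether keeps the aryloxy group on the outside of the triene terminus, an excess of 19 should outrun acylation of the new phenol by the ketene, and even a stepwise addition through a zwitterion should collapse to the same carbon skeleton.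

Step 13
Reactants: 24 allyl ester diaryl ether
Product: 25 2-[3-(tert-butoxycarbonyl)-2-(dimethoxymethyl)-6-hydroxy-5-methyl-4-(triisopropylsilyloxy)phenoxy]-3-[(tert-butyldiphenylsilyloxy)methyl]-4-methoxy-6-methylbenzoic acid
Conditions: Pd(PPh3)4 (cat.), morpholine, THF, rt
Reagents that add atoms: none
Why: Tsuji–Trost deallylation; zerovalent palladium ionises the allyl ester and morpholine takes up the allyl group, leaving the tert-butyl ester, acetal and silyl ethers untouched.

Step 14
Reactants: 25 ring A carboxylic acid carrying the free C2 phenol on ring B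
Product: 27 silyl-protected depsidone tert-butyl ester dimethyl acetal (seven-membered lactone between the ring A carboxyl and the C2 oxygen of ring B), via O-acylisourea 26 (not isolated)
Conditions: DCC, DMAP (cat.), CH2Cl2 (high dilution), rt
Reagents that add atoms: none
Why: Steglich-type lactonisation; the phenol ortho to the ether oxygen attacks the activated acid and closes the seven-membered ring (7-exo-trig), while the other ring B oxygen is silylated.

Step 15
Reactants: 27 silyl-protected depsidone tert-butyl ester dimethyl acetal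
Product: 28 racemic lactol (3-hydroxyphthalide ring fused at C5/C6 of ring B; both silyl ethers retained)
Conditions: TFA/CH2Cl2/H2O (10:10:1), 0 °C → rt
Reagents that add atoms: water, O
Why: Acidolysis removes the tert-butyl group as isobutene and hydrolyses the acetal, and the ortho carboxylic acid adds to the aldehyde to close the five-membered lactol as a racemate; TBDPS and aryl TIPS ethers should tolerate these conditions.

Step 16
Reactants: 28 racemic lactol; 29 (S)-1-phenylethanol
Product: 31 (R)-configured (S)-1-phenylethyl acetal of the silyl-protected lactol, via acetal epimer pair 30 (not isolated)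
Conditions: 29 (excess), camphorsulfonic acid (cat.), 4 Å MS, 1,2-dichloroethane, 40 °C; chromatography on SiO2; remaining epimer fraction returned to the same acid conditions
Reagents that add atoms: none
Why: Acid-catalysed pseudo-ester (acetal) formation through the acyloxy-stabilised oxocarbenium ion; the acetal carbon forms without facial control, so the crude product is the pair of acetal-carbon epimers 30, from which the (R)-acetal 31 is secured by chromatographic separation of diastereomers, while the unwanted fraction of 30 re-equilibrates through the same cation when returned to the acid.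

Step 17
Reactants: 31 (R)-acetal of the silyl-protected depsidone
Product: 32 desilylated (R)-acetal (free CH2OH on ring A, free C4 phenol on ring B)
Conditions: HF·pyridine, pyridine, THF, 0 °C → rt
Reagents that add atoms: none
Why: Buffered fluoride desilylation of the primary TBDPS ether and the aryl TIPS ether; the acetal carbon is locked and cannot epimerise, and the aryl ester is not opened by this non-basic reagent.

Step 18
Reactants: 32 desilylated (R)-acetal
Product: 33 target CNP0367167.1, (R)-lactol
Conditions: H2 (1 atm), 10% Pd/C, EtOAc, 0 °C → rt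
Reagents that add atoms: none
Why: Hydrogenolysis of the benzylic C–O bond of the 1-phenylethyl group, as in debenzylation of benzyl glycosides; the bond to the acetal carbon is not broken, so the R configuration secured in step 16 is retained.

**Compound list**

1 | orsellinic acid (2,4-dihydroxy-6-methylbenzoic acid) | Cc1cc(O)cc(O)c1C(=O)O | starting material
2 | allyl 2,4-dihydroxy-6-methylbenzoate | C=CCOC(=O)c1c(C)cc(O)cc1O | intermediate
3 | allyl 2-hydroxy-4-methoxy-6-methylbenzoate | C=CCOC(=O)c1c(C)cc(OC)cc1O | intermediate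
4 | allyl 3-formyl-2-hydroxy-4-methoxy-6-methylbenzoate | C=CCOC(=O)c1c(C)cc(OC)c(C=O)c1O | intermediate
5 | allyl 2-hydroxy-3-(hydroxymethyl)-4-methoxy-6-methylbenzoate | C=CCOC(=O)c1c(C)cc(OC)c(CO)c1O | intermediate
6 | allyl 3-[(tert-butyldiphenylsilyloxy)methyl]-2-hydroxy-4-methoxy-6-methylbenzoate (ArOH) | C=CCOC(=O)c1c(C)cc(OC)c(CO[Si](c2ccccc2)(c2ccccc2)C(C)(C)C)c1O | intermediate
7 | methyl 3,3-dimethoxypropanoate | COC(OC)CC(=O)OC | starting material
8 | sodium (Z)-2-(dimethoxymethyl)-3-methoxy-3-oxoprop-1-en-1-olate | [Na+].[O-]/C=C(\C(=O)OC)C(OC)OC | intermediate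
9 | methyl (Z)-2-(dimethoxymethyl)-3-(tosyloxy)acrylate | Cc1ccc(cc1)S(=O)(=O)O/C=C(\C(=O)OC)C(OC)OC | intermediate
10 | methyl (E)-3-(aryloxy)-2-(dimethoxymethyl)acrylate (aryl = Ar) | C=CCOC(=O)c1c(C)cc(OC)c(CO[Si](c2ccccc2)(c2ccccc2)C(C)(C)C)c1O/C=C(\C(OC)OC)C(=O)OC | intermediate
11 | (E)-3-(aryloxy)-2-(dimethoxymethyl)acrylic acid | C=CCOC(=O)c1c(C)cc(OC)c(CO[Si](c2ccccc2)(c2ccccc2)C(C)(C)C)c1O/C=C(\C(OC)OC)C(=O)O | intermediate
12 | mono-tert-butyl malonate | CC(C)(C)OC(=O)CC(=O)O | starting material
13 | (E)-3-(aryloxy)-2-(dimethoxymethyl)-1-(imidazol-1-yl)prop-2-en-1-one | C=CCOC(=O)c1c(C)cc(OC)c(CO[Si](c2ccccc2)(c2ccccc2)C(C)(C)C)c1O/C=C(\C(OC)OC)C(=O)n1ccnc1 | intermediate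
14 | tert-butyl (E)-5-(aryloxy)-4-(dimethoxymethyl)-3-oxopent-4-enoate | C=CCOC(=O)c1c(C)cc(OC)c(CO[Si](c2ccccc2)(c2ccccc2)C(C)(C)C)c1O/C=C(\C(OC)OC)C(=O)CC(=O)OC(C)(C)C | intermediate
15 | tert-butyl (E)-5-(aryloxy)-2-diazo-4-(dimethoxymethyl)-3-oxopent-4-enoate | C=CCOC(=O)c1c(C)cc(OC)c(CO[Si](c2ccccc2)(c2ccccc2)C(C)(C)C)c1O/C=C(\C(OC)OC)C(=O)C(=[N+]=[N-])C(=O)OC(C)(C)C | intermediate
16 | ethyl acetate | CCOC(C)=O | starting material
17 | lithium 1,1-dibromoprop-1-en-2-olate | [Li+].CC([O-])=C(Br)Br | intermediate
18 | lithium prop-1-yn-1-olate | [Li+].CC#C[O-] | intermediate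
19 | 1-(triisopropylsilyloxy)prop-1-yne | CC#CO[Si](C(C)C)(C(C)C)C(C)C | intermediate
20 | alkenyl(tert-butoxycarbonyl)ketene (aryloxy cis to the acetal) | C=CCOC(=O)c1c(C)cc(OC)c(CO[Si](c2ccccc2)(c2ccccc2)C(C)(C)C)c1O/C=C(\C(OC)OC)C(=C=O)C(=O)OC(C)(C)C | intermediate
21 | racemic 4-alkenyl-4-(tert-butoxycarbonyl)-2-methyl-3-(triisopropylsilyloxy)cyclobut-2-enone | C=CCOC(=O)c1c(C)cc(OC)c(CO[Si](c2ccccc2)(c2ccccc2)C(C)(C)C)c1O/C=C(\C(OC)OC)C1(C(=O)OC(C)(C)C)C(=O)C(C)=C1O[Si](C(C)C)(C(C)C)C(C)C | intermediate
22 | dienylketene (ketenyl and alkenyl groups cis on the central double bond; aryloxy cis to the acetal) | C=CCOC(=O)c1c(C)cc(OC)c(CO[Si](c2ccccc2)(c2ccccc2)C(C)(C)C)c1O/C=C(\C(OC)OC)/C(C(=O)OC(C)(C)C)=C(\C(C)=C=O)O[Si](C(C)C)(C(C)C)C(C)C | intermediate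
23 | racemic 6-aryloxy-cyclohexa-2,4-dienone tautomer of 24 | C=CCOC(=O)c1c(C)cc(OC)c(CO[Si](c2ccccc2)(c2ccccc2)C(C)(C)C)c1OC1C(=O)C(C)=C(O[Si](C(C)C)(C(C)C)C(C)C)C(C(=O)OC(C)(C)C)=C1C(OC)OC | intermediate
24 | allyl 2-[3-(tert-butoxycarbonyl)-2-(dimethoxymethyl)-6-hydroxy-5-methyl-4-(triisopropylsilyloxy)phenoxy]-3-[(tert-butyldiphenylsilyloxy)methyl]-4-methoxy-6-methylbenzoate | C=CCOC(=O)c1c(C)cc(OC)c(CO[Si](c2ccccc2)(c2ccccc2)C(C)(C)C)c1Oc1c(O)c(C)c(O[Si](C(C)C)(C(C)C)C(C)C)c(C(=O)OC(C)(C)C)c1C(OC)OC | intermediate
25 | corresponding ring A benzoic acid of 24 | OC(=O)c1c(C)cc(OC)c(CO[Si](c2ccccc2)(c2ccccc2)C(C)(C)C)c1Oc1c(O)c(C)c(O[Si](C(C)C)(C(C)C)C(C)C)c(C(=O)OC(C)(C)C)c1C(OC)OC | intermediate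
26 | O-acylisourea of 25 with DCC | O=C(OC(=NC1CCCCC1)NC1CCCCC1)c1c(C)cc(OC)c(CO[Si](c2ccccc2)(c2ccccc2)C(C)(C)C)c1Oc1c(O)c(C)c(O[Si](C(C)C)(C(C)C)C(C)C)c(C(=O)OC(C)(C)C)c1C(OC)OC | intermediate
27 | silyl-protected depsidone with C5 CO2tBu and C6 CH(OMe)2 on ring B | COc1cc(C)c2c(c1CO[Si](c4ccccc4)(c5ccccc5)C(C)(C)C)Oc1c(c(C)c(O[Si](C(C)C)(C(C)C)C(C)C)c(C(=O)OC(C)(C)C)c1C(OC)OC)OC2=O | intermediate
28 | racemic lactol, silyl ethers retained | COc1cc(C)c2c(c1CO[Si](c4ccccc4)(c5ccccc5)C(C)(C)C)Oc1c(c(C)c(O[Si](C(C)C)(C(C)C)C(C)C)c3c1C(O)OC3=O)OC2=O | intermediate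
29 | (S)-1-phenylethanol | O[C@@H](C)c1ccccc1 | starting material
30 | pair of acetal-carbon epimers of the (S)-1-phenylethyl mixed acetal (acetal carbon R and S; silyl ethers retained) | COc1cc(C)c2c(c1CO[Si](c4ccccc4)(c5ccccc5)C(C)(C)C)Oc1c(c(C)c(O[Si](C(C)C)(C(C)C)C(C)C)c3c1C(O[C@@H](C)c6ccccc6)OC3=O)OC2=O | intermediate
31 | mixed acetal with (R)-configured acetal carbon and (S)-1-phenylethoxy group, silyl ethers retained | COc1cc(C)c2c(c1CO[Si](c4ccccc4)(c5ccccc5)C(C)(C)C)Oc1c(c(C)c(O[Si](C(C)C)(C(C)C)C(C)C)c3c1[C@H](O[C@@H](C)c6ccccc6)OC3=O)OC2=O | intermediate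
32 | desilylated (R)-acetal with (S)-1-phenylethoxy group | COc1cc(C)c2c(c1CO)Oc1c(c(C)c(O)c3c1[C@H](O[C@@H](C)c6ccccc6)OC3=O)OC2=O | intermediate
33 | CNP0367167.1, (R)-lactol | COc1cc(C)c2c(c1CO)Oc1c(c(C)c(O)c3c1[C@H](O)OC3=O)OC2=O | target

**Totals.** 18 steps; longest linear sequence 16 steps (steps 1–5, 7–10, 12–18).

**Steps most likely to fail**

1. **Step 12.** The ester-substituted ketene may be diverted before ring B closes: the ynol ether may add across the ketene and ester carbonyl as an oxa-diene, the ketene may acylate the new phenol, or the carbene may react before it rearranges. Photoisomerisation of the enol ether may also slow the 6π closure. The fallback sets out from 11 and returns at 24. It leaves the ester off the diazo carbon so that the benzannulation runs in its established form, then adds the carboxyl by standard arene chemistry. Acid 11 is converted through its isobutyl mixed anhydride (iBuOCOCl, N-methylmorpholine, THF, −20 °C) and TMSCHN2 into (E)-4-(aryloxy)-1-diazo-3-(dimethoxymethyl)but-3-en-2-one F1. Irradiation of F1 with 19 under the conditions of step 12 should give the carboxyl-free ring B phenol F2. NBS (CH2Cl2, −78 °C) should brominate the only open position of ring B, para to the new phenol, to give bromide F3. Deprotonation of the phenol (NaH), bromine–lithium exchange (tBuLi, THF, −100 °C) and quenching with Boc2O should give the tert-butyl ester tert-butyl carbonate F4. Pyrrolidine (CH2Cl2, rt) removes the aryl carbonate and returns 24.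

2. **Step 18.** Over-reduction may occur: hydrogenolysis of the free benzylic alcohol of ring A or of the benzylic C–O bond inside the lactol ring may compete with cleavage of the 1-phenylethyl group. The fallback sets out from 28 and returns at 33 without an auxiliary or hydrogen. Lactol 28 is desilylated with HF·pyridine to the racemic lactol F5. Its enantiomers are separated by preparative chromatography on a chiral stationary phase (supercritical CO2/MeCN, neutral, cold) to give 33. The (S)-lactol F6 can be racemised with a trace of acid and resubmitted.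

3. **Step 9.** Conjugate addition–elimination at the β-carbon, with imidazole or the malonate displacing the aryloxy group, may compete with acyl transfer. The fallback sets out from 11 and returns at 15, bypassing steps 9 and 10. Acid 11 is converted under neutral conditions (1-chloro-N,N,2-trimethylprop-1-en-1-amine, CH2Cl2, 0 °C) into (E)-3-(aryloxy)-2-(dimethoxymethyl)acryloyl chloride F7. F7 is added to lithiated tert-butyl diazoacetate (tBuO2CCHN2, LiN(iPr)2, THF, −78 °C), which should give 15 directly by C-acylation.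

**Further compounds**

F1 | step 12 | (E)-4-(aryloxy)-1-diazo-3-(dimethoxymethyl)but-3-en-2-one (aryl = Ar) | C=CCOC(=O)c1c(C)cc(OC)c(CO[Si](c2ccccc2)(c2ccccc2)C(C)(C)C)c1O/C=C(\C(OC)OC)C(=O)C=[N+]=[N-]
F2 | step 12 | allyl 3-[(tert-butyldiphenylsilyloxy)methyl]-2-[2-(dimethoxymethyl)-6-hydroxy-5-methyl-4-(triisopropylsilyloxy)phenoxy]-4-methoxy-6-methylbenzoate | C=CCOC(=O)c1c(C)cc(OC)c(CO[Si](c2ccccc2)(c2ccccc2)C(C)(C)C)c1Oc1c(O)c(C)c(O[Si](C(C)C)(C(C)C)C(C)C)cc1C(OC)OC
F3 | step 12 | allyl 2-[3-bromo-2-(dimethoxymethyl)-6-hydroxy-5-methyl-4-(triisopropylsilyloxy)phenoxy]-3-[(tert-butyldiphenylsilyloxy)methyl]-4-methoxy-6-methylbenzoate | C=CCOC(=O)c1c(C)cc(OC)c(CO[Si](c2ccccc2)(c2ccccc2)C(C)(C)C)c1Oc1c(O)c(C)c(O[Si](C(C)C)(C(C)C)C(C)C)c(Br)c1C(OC)OC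
F4 | step 12 | allyl 2-[3-(tert-butoxycarbonyl)-6-(tert-butoxycarbonyloxy)-2-(dimethoxymethyl)-5-methyl-4-(triisopropylsilyloxy)phenoxy]-3-[(tert-butyldiphenylsilyloxy)methyl]-4-methoxy-6-methylbenzoate | C=CCOC(=O)c1c(C)cc(OC)c(CO[Si](c2ccccc2)(c2ccccc2)C(C)(C)C)c1Oc1c(OC(=O)OC(C)(C)C)c(C)c(O[Si](C(C)C)(C(C)C)C(C)C)c(C(=O)OC(C)(C)C)c1C(OC)OC
F5 | step 18 | racemic lactol (racemate of 33) | COc1cc(C)c2c(c1CO)Oc1c(c(C)c(O)c3c1C(O)OC3=O)OC2=O
F6 | step 18 | (S)-lactol, enantiomer of 33 | COc1cc(C)c2c(c1CO)Oc1c(c(C)c(O)c3c1[C@@H](O)OC3=O)OC2=O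
F7 | step 9 | (E)-3-(aryloxy)-2-(dimethoxymethyl)acryloyl chloride (aryl = Ar) | C=CCOC(=O)c1c(C)cc(OC)c(CO[Si](c2ccccc2)(c2ccccc2)C(C)(C)C)c1O/C=C(\C(OC)OC)C(Cl)=O
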